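**Structural features**

The target is a dearomatised acylphloroglucinol made of two fused six-membered rings. Ring A (C4a, C5, C6, C7, C8, C8a) is a cyclohexene-dione whose C5 and C7 carbonyls flank the quaternary C6. Ring B (O1, C2, C3, C4, C4a, C8a) is a 2,3-dimethyl-dihydropyran whose C4 is the enolised acyl carbon and whose O1 sits on C8a. C6 carries a prenyl group and a C11 chain, 5-methyl-2-(2-methylprop-1-enyl)hex-5-enyl; C8 carries a 1-phenyl-2-carboxyethyl arm. There are five stereocentres: C2 (S) and C3 (R) are adjacent and cis in ring B, C6 (S) and the chain methine (R) stand in a 1,3 relationship, and the benzylic centre (R) on the C8 arm is isolated from the others. C3 is alpha to the C4 carbonyl and the cis isomer is the less stable epimer, so base is a standing threat. The three electron-rich alkenes exclude strong acid and hydrogenation late in the route, and in any aromatic precursor the acid arm closes onto O7 as a lactone. The real difficulty is ring A: four different substituents on adjacent carbons of a phloroglucinol ring in which C6 and C8 are electronically similar, with C6 ending as a quaternary stereocentre that bears two CH2 groups differing only beyond the second atom. The key step exploits the C3–C4 bond of ring B: C4, attached to C4a of ring A, is bonded to a methyl-bearing C3 that sits next to the O1-bearing C2, which is the pattern of an aryl aldehyde carbon added across a vinyl group tethered through O1.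

**Logic of the disconnections**

19 to 18: the acid and O7 are rejoined as the lactone (O7–acyl bond). This keeps the acid masked and leaves O5 as the only free oxygen on ring A for the step before. The forward hydrolysis must open the enol ester without epimerising C3.

18 to 16 and 17: the C6–CH2 bond to the prenyl group is cut, which removes the quaternary stereocentre and returns ring A to an aromatic ring. Prenyl is chosen as the last group because it is the better allyl electrophile. The forward step must alkylate carbon rather than oxygen, at the unsubstituted allyl terminus, on the face that gives 6S.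

16 to 14 and 15: the C8–CH(Ph) bond and the O7–acyl bond are cut together, removing the lactone ring and the benzylic stereocentre. In 14, C8 is the only unsubstituted ring carbon, so regiochemistry is not in question. The forward annulation must be non-acidic because of the alkenes and must set the benzylic centre by catalyst control.

14 to 12 and 13: the trisubstituted C=C of the chain is cut to an aldehyde (as its lactol) and an isopropylidene ylide. The olefination is placed before any aryl lactone exists, because the ylide would attack one. It must not epimerise the centre alpha to the aldehyde.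

12 to 9 and 10 (through 11): the CH2–CH bond of the chain is cut, with the ring methylene as electrophile and the aldehyde alpha-carbon as an enamine nucleophile. This sets the methine with a predictable shielding model and uses a simple aldehyde. The enamine must capture 11 faster than the still-open C8 of a second molecule.

9 to 7 and 8: the C6–CH2 bond is cut to a one-carbon electrophile. C6 is addressed before C8 because in 7 it lies between both hydroxyls and is the innately more reactive carbon. The forward step must stop at one substitution.

7 to 6: the two O–CH2OCH3 bonds are cut. Both phenols are released together because the plan wants C6 chemistry first, so staged protection gains nothing.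

6 to 5: the C3–C4 bond is cut, which removes ring B and the C3 stereocentre and leaves an aldehyde with an O-tethered vinyl group. The forward step must give the cis isomer and not equilibrate it. The descriptors are mutually consistent: the (S)-ether centre of 5 becomes C2 (S), and with 3R the two methyls of 6 are cis, as in 19. Both phenols of 5 are kept as MOM ethers because these are small enough for the di-ortho-substituted aldehyde and inert to carbene and amidine (aryl esters would acylate the carbene, silyl ethers could be stripped), and they leave together in mild acid. The refinement lies in the base loading, which is held below the azolium loading.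

5 to 3 and 4: the O–C2 bond is cut. C2 comes from a commercial chiral alcohol; the forward etherification must proceed with clean inversion.

3 to 1 and 2: two O–C bonds are cut. The selectivity rests on the third hydroxyl being hydrogen-bonded to the formyl group.

**Other disconnections considered**

Alternative 1: The cut is the CH2–CH bond of the C6 chain, made on the tricyclic sulfone A1 in which the lactone already spans C8 and O7. In the forward key step, base expels sulfinate from A1 to give an ortho-quinone methide at C6, the enamine of 10 with a diarylprolinol silyl ether adds to it, and hydrolysis leaves the lactol A2 closed on O5.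
- In its favour: the methine is set by a well-understood shielding model, and with C8 blocked the methide cannot be captured by a second ring. On that point it is better than step 6 of the chosen route, which makes the same bond with C8 still open.
- Against it here: it needs the C8/O7 lactone before any C6 chemistry, whereas the first electrophile on the 5-hydroxy chromanone is expected at C6. The isopropylidene ylide that must follow would meet an aryl lactone with acidic alpha-hydrogens. It also leaves ring B and the cis pair unaddressed.
- Comparison: structurally it concerns a side-chain bond, not ring B, so it complements the chosen key step and does not replace it. Mechanistically both are organocatalytic and each sets one stereocentre; the sense of the enamine step is the more predictable, which is a point in its favour. In step economy the two are equal, since the chain costs the same three operations either way.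

Alternative 2: The cut is two bonds of ring A, C7–C8 and C4a–C5. In the forward key step, MgCl2 and triethylamine enolise the pyranone acetate A3 at its exocyclic methylene, which is C-acylated by the acid chloride A4; DBU then drives attack of C4a on the methyl ester to close ring A as the trione A5.
- In its favour: ring A is never aromatic, so there is no C6/C8 regiochemistry and no dearomatisation. The quaternary C6 is fixed in an acyclic malonate where it can be purified and assigned. On the quaternary centre it is better than the chosen plan, and it is convergent.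
- Against it here: A4 needs an enantioselective malonate quaternary centre with two similar alkyl groups and differentiated carboxyls. A3 needs its own cis-2,3-dimethyl pyranone synthesis with the same C3 lability. The C8 ester must later be removed and the benzylic arm installed with control, and the DBU stage threatens C3.
- Comparison: structurally it builds ring A, not ring B. Mechanistically it is robust two-electron acylation chemistry but strongly basic, against a neutral isomerisation. In step economy it is expected to be longer overall, since two fragments each need several steps, though it is more convergent.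

Alternative 3: The cut is the O1–C2 bond of ring B. In the forward key step, quinine or quinidine (the one that gives 2S) promotes intramolecular oxa-Michael addition of the free phenol of A6 to the beta-carbon of its ortho tigloyl group, giving A7; C2 is set by C–O bond formation and C3 by protonation.
- In its favour: the tigloyl unit is cheap, both ring B centres arise in one step without a chiral alcohol or a Mitsunobu reaction, and the precedent is as good as that of the chosen step. Because the lactone is in place before ring B, the arene can be elaborated from symmetric phloroglucinol and the C6/C8 question is settled early. On that point it is better than the chosen plan.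
- Against it here: the addition is reversible, so C2 can be lost by retro-addition and C3, set by protonation, tends to drift to the trans epimer. The alkaloid must also override the existing benzylic centre, and the tigloyl group must first be placed regioselectively.
- Comparison: both close ring B. The chosen step forms a C–C bond irreversibly and takes C2 intact from the chiral pool, so only C3 needs control, whereas the oxa-Michael route must control two centres under equilibrating conditions. Step economy is comparable.

Key step: step 3

Assumption: the antipodes named for the chiral triazolium salt (step 8) and for the bisphosphine ligand (step 9) are taken to be the matched ones; each is sold in both forms, and the mirror-image catalyst is used if a first run shows the opposite sense. The triazolium salt of step 3 is also sold in both forms, and its enantiomer is chosen from a first run so that C3 is formed as R.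
Assumption: aldehyde 10 is taken to be a purchasable catalogue compound.

Step 1
Reactants: 1 2,4,6-trihydroxybenzaldehyde; 2 chloromethyl methyl ether
Product: 3 2-hydroxy-4,6-bis(methoxymethoxy)benzaldehyde
Conditions: 2 (2.2 equiv), i-Pr2NEt, CH2Cl2, 0 °C → rt
Reagents that add atoms: none
Why: Williamson-type O-alkylation of the two more acidic phenols; the third hydroxyl is held in a hydrogen bond to the formyl group and should be left untouched at this stoichiometry.

Step 2
Reactants: 3 2-hydroxy-4,6-bis(methoxymethoxy)benzaldehyde; 4 (R)-but-3-en-2-ol
Product: 5 2-[(2S)-but-3-en-2-yloxy]-4,6-bis(methoxymethoxy)benzaldehyde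
Conditions: PPh3, DIAD, THF, 0 °C → rt
Reagents that add atoms: none
Why: Mitsunobu etherification; the acidic formyl-conjugated phenol displaces the activated secondary allylic alcohol by SN2 with inversion, so (R)-4 gives the (S)-ether, and low temperature keeps SN2' leakage small.

Step 3
Reactants: 5 2-[(2S)-but-3-en-2-yloxy]-4,6-bis(methoxymethoxy)benzaldehyde
Product: 6 (2S,3R)-5,7-bis(methoxymethoxy)-2,3-dimethylchroman-4-one (cis)
Conditions: cis-2-mesityl-5a,10b-dihydro-4H,6H-indeno[2,1-b][1,2,4]triazolo[4,3-d][1,4]oxazin-2-ium chloride (20 mol %; the antipode that gives (2S,3R)-6), DBU (15 mol %), 1,4-dioxane, 80 °C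
Reagents that add atoms: none
Why: The triazolylidene freed by DBU adds to the aldehyde to give the Breslow intermediate, whose carbinol carbon bonds to the internal alkene carbon while its O–H proton passes to the terminal carbon in one concerted, asynchronous Conia-ene-like transition state; collapse of the adduct releases the ketone and the carbene. The closest known reaction type is the carbene-catalysed intramolecular hydroacylation of unactivated alkenes in 2-allyloxybenzaldehydes to 3-methylchroman-4-ones, here applied to an alpha-branched allyl ether. Ring B closes in the 6-exo-trig mode, and the alkene terminus becomes the C3 methyl. C2 is not touched and keeps the S configuration set in step 2. C3 is created by the choice of alkene face; the chiral triazolylidene, matched to the ether centre, should deliver the acyl carbon to the face that gives 3R, cis to the C2 methyl. The step needs exo over endo closure, which the short O1 tether secures, and hydroacylation over benzoin coupling, which the two ortho substituents of the aldehyde secure by blocking dimerisation. It also needs the kinetic cis product to survive; for this the amidine is kept below the azolium loading so that no free base remains, and the reaction is stopped at full conversion.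

Step 4
Reactants: 6 (2S,3R)-5,7-bis(methoxymethoxy)-2,3-dimethylchroman-4-one
Product: 7 (2S,3R)-5,7-dihydroxy-2,3-dimethylchroman-4-one
Conditions: HCl (cat.), MeOH, 40 °C
Reagents that add atoms: none
Why: Acid-catalysed acetal exchange releases both phenols; methanol carries the formaldehyde unit away as its dimethyl acetal so that it cannot hydroxymethylate the ring, and mild protic acid should not enolise C3 fast enough to erode the cis pair.

Step 5
Reactants: 7 (2S,3R)-5,7-dihydroxy-2,3-dimethylchroman-4-one; 8 formaldehyde (37 % aqueous)
Product: 9 (2S,3R)-5,7-dihydroxy-2,3-dimethyl-6-[(4-methylphenyl)sulfonylmethyl]chroman-4-one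
Conditions: 8 (1.0 equiv), p-TolSO2Na (1.5 equiv), HCO2H/H2O, rt
Reagents that add atoms: sodium 4-methylbenzenesulfinate, Cc1ccc(cc1)S(=O)[O-].[Na+]
Why: Three-component Mannich-type sulfonylmethylation (hydroxymethylation, loss of water to a quinone methide, capture by sulfinate). C6 should react first because it lies between both hydroxyls and is the enol-like carbon of the hydrogen-bonded 5-hydroxy-4-keto system; one equivalent of 8 and excess sulfinate limit double substitution and diarylmethane formation.

Step 6
Reactants: 9 (2S,3R)-5,7-dihydroxy-2,3-dimethyl-6-[(4-methylphenyl)sulfonylmethyl]chroman-4-one; 10 5-methylhex-5-enal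
Product: 12 (2S,3R,7R)-5,8-dihydroxy-2,3-dimethyl-7-(3-methylbut-3-en-1-yl)-2,3,7,8-tetrahydro-4H,6H-pyrano[3,2-g]chromen-4-one (lactol on O7; mixture of C8 anomers), via ortho-quinone methide 11 (not isolated)
Conditions: 10 (3 equiv), (S)-2-[diphenyl(trimethylsilyloxy)methyl]pyrrolidine (20 mol %), NaHCO3, CH2Cl2/H2O, rt
Reagents that add atoms: none
Why: Base-induced 1,4-elimination of sulfinate gives 11, which is intercepted in a Michael addition by the E-enamine of 10 (organocatalytic alpha-alkylation of an aldehyde, formal [4+2]). The diphenyl(silyloxy)methyl group shields one enamine face, so the methide adds to the other and the methine is set as R, the same sense this catalyst shows with other electrophiles; iminium hydrolysis and hemiacetal closure on O7 give the lactol.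

Step 7
Reactants: 12 the O7 lactol from step 6; 13 isopropyltriphenylphosphonium iodide
Product: 14 (2S,3R)-5,7-dihydroxy-2,3-dimethyl-6-[(2R)-5-methyl-2-(2-methylprop-1-en-1-yl)hex-5-en-1-yl]chroman-4-one
Conditions: 13 (3.5 equiv), KHMDS (3.4 equiv), THF, 0 °C; then 12, −78 → 0 °C
Reagents that add atoms: none
Why: Wittig olefination of the open hydroxy-aldehyde form of the lactol; the extra ylide deprotonates the lactol and phenol hydroxyls, and the resulting 5-phenoxide turns the C4 ketone into a vinylogous carboxylate that is neither attacked nor enolised toward C3. Fast olefination at low temperature should leave the alpha stereocentre intact, and no lactone is yet present to compete.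

Step 8
Reactants: 14 (2S,3R)-5,7-dihydroxy-2,3-dimethyl-6-[(2R)-5-methyl-2-(2-methylprop-1-en-1-yl)hex-5-en-1-yl]chroman-4-one; 15 3-phenylprop-2-ynal
Product: 16 (2S,3R,10R)-5-hydroxy-2,3-dimethyl-6-[(2R)-5-methyl-2-(2-methylprop-1-en-1-yl)hex-5-en-1-yl]-10-phenyl-2,3,9,10-tetrahydro-4H,8H-pyrano[2,3-f]chromene-4,8-dione
Conditions: 15 (1.5 equiv), (5aR,10bS)-2-mesityl-5a,10b-dihydro-4H,6H-indeno[2,1-b][1,2,4]triazolo[4,3-d][1,4]oxazin-2-ium chloride (10 mol %), toluene, 40 °C
Reagents that add atoms: none
Why: Carbene redox activation of the ynal gives an alpha,beta-unsaturated acyl azolium; O7 adds to it, a Coates–Claisen [3,3] shift forms the C8–C bond at the only unsubstituted ring carbon, and lactonisation on O7 releases the carbene. The chiral triazolylidene selects the face of the beta-carbon and should set the benzylic centre as R; the conditions are free of added base and acid, so C3 and the alkenes are not at risk.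

Step 9
Reactants: 16 the tricyclic lactone from step 8; 17 3-methylbut-2-en-1-yl acetate (prenyl acetate)
Product: 18 (2S,3R,6S,10R)-2,3-dimethyl-6-(3-methylbut-2-en-1-yl)-6-[(2R)-5-methyl-2-(2-methylprop-1-en-1-yl)hex-5-en-1-yl]-10-phenyl-2,3,9,10-tetrahydropyrano[2,3-f]chromene-4,5,8(6H)-trione
Conditions: 17 (1.5 equiv), Pd2(dba)3·CHCl3 (2.5 mol %), N,N'-[(1R,2R)-cyclohexane-1,2-diyl]bis[2-(diphenylphosphanyl)benzamide] (7.5 mol %), K2CO3 (1.1 equiv), 1,4-dioxane, rt
Reagents that add atoms: none
Why: Tsuji–Trost-type dearomative allylic alkylation; the 5-phenoxide attacks the unsubstituted terminus of the prenyl–palladium complex through C6, the only ortho carbon open to it while O7 is tied up in the lactone, and gives the cross-conjugated dienone. Any O-prenyl ether can re-ionise on zerovalent palladium and be funnelled to the C-alkylated product; the C2-symmetric bisphosphine should set C6 as S.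

Step 10
Reactants: 18 the dearomatised lactone from step 9
Product: 19 (3R)-3-[(2S,3R,6S)-4-hydroxy-2,3-dimethyl-6-(3-methylbut-2-en-1-yl)-6-[(2R)-5-methyl-2-(2-methylprop-1-en-1-yl)hex-5-en-1-yl]-5,7-dioxo-3,5,6,7-tetrahydro-2H-chromen-8-yl]-3-phenylpropanoic acid (CNP0155375.3)
Conditions: LiOH, THF/H2O, 0 °C; then 1 M HCl
Reagents that add atoms: water (as aqueous LiOH), O
Why: Saponification of the enol-ester lactone, the most electrophilic carbonyl present; once it is open, the ring A oxygens form a delocalised vinylogous carboxylate that protects C3 from enolisation, and acidification gives the enol-triketone acid.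

**Compound list**

1 | 2,4,6-trihydroxybenzaldehyde | O=Cc1c(O)cc(O)cc1O | starting material
2 | chloromethyl methyl ether | COCCl | starting material
3 | 2-hydroxy-4,6-bis(methoxymethoxy)benzaldehyde | COCOc1cc(O)c(C=O)c(OCOC)c1 | intermediate
4 | (R)-but-3-en-2-ol | C=C[C@@H](C)O | starting material
5 | 2-[(2S)-but-3-en-2-yloxy]-4,6-bis(methoxymethoxy)benzaldehyde | C=C[C@H](C)Oc1cc(OCOC)cc(OCOC)c1C=O | intermediate
6 | (2S,3R)-5,7-bis(methoxymethoxy)-2,3-dimethylchroman-4-one | COCOc1cc(OCOC)c2C(=O)[C@H](C)[C@H](C)Oc2c1 | intermediate
7 | (2S,3R)-5,7-dihydroxy-2,3-dimethylchroman-4-one | Oc1cc(O)c2C(=O)[C@H](C)[C@H](C)Oc2c1 | intermediate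
8 | formaldehyde | C=O | starting material
9 | (2S,3R)-5,7-dihydroxy-2,3-dimethyl-6-[(4-methylphenyl)sulfonylmethyl]chroman-4-one | Oc1cc2c(C(=O)[C@H](C)[C@H](C)O2)c(O)c1CS(=O)(=O)c1ccc(C)cc1 | intermediate
10 | 5-methylhex-5-enal | C=C(C)CCCC=O | starting material
11 | (2S,3R)-5-hydroxy-2,3-dimethyl-6-methylidene-2,3-dihydro-4H-chromene-4,7(6H)-dione (ortho-quinone methide) | C=C1C(=O)C=C2C(C(=O)[C@H](C)[C@H](C)O2)=C1O | intermediate (formed in the flask, not isolated)
12 | (2S,3R,7R)-5,8-dihydroxy-2,3-dimethyl-7-(3-methylbut-3-en-1-yl)-2,3,7,8-tetrahydro-4H,6H-pyrano[3,2-g]chromen-4-one (anomers) | C=C(C)CC[C@@H]1Cc2c(OC1O)cc3c(C(=O)[C@H](C)[C@H](C)O3)c2O | intermediate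
13 | isopropyltriphenylphosphonium iodide | CC(C)[P+](c1ccccc1)(c1ccccc1)c1ccccc1.[I-] | starting material
14 | (2S,3R)-5,7-dihydroxy-2,3-dimethyl-6-[(2R)-5-methyl-2-(2-methylprop-1-en-1-yl)hex-5-en-1-yl]chroman-4-one | C=C(C)CC[C@@H](C=C(C)C)Cc1c(O)cc2c(C(=O)[C@H](C)[C@H](C)O2)c1O | intermediate
15 | 3-phenylprop-2-ynal | O=CC#Cc1ccccc1 | starting material
16 | (2S,3R,10R)-5-hydroxy-2,3-dimethyl-6-[(2R)-5-methyl-2-(2-methylprop-1-en-1-yl)hex-5-en-1-yl]-10-phenyl-2,3,9,10-tetrahydro-4H,8H-pyrano[2,3-f]chromene-4,8-dione | C=C(C)CC[C@@H](C=C(C)C)Cc1c(O)c2C(=O)[C@H](C)[C@H](C)Oc2c2[C@@H](c3ccccc3)CC(=O)Oc12 | intermediate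
17 | 3-methylbut-2-en-1-yl acetate | CC(C)=CCOC(C)=O | starting material
18 | (2S,3R,6S,10R)-2,3-dimethyl-6-(3-methylbut-2-en-1-yl)-6-[(2R)-5-methyl-2-(2-methylprop-1-en-1-yl)hex-5-en-1-yl]-10-phenyl-2,3,9,10-tetrahydropyrano[2,3-f]chromene-4,5,8(6H)-trione | C=C(C)CC[C@@H](C=C(C)C)C[C@@]1(CC=C(C)C)C(=O)C2=C(O[C@@H](C)[C@@H](C)C2=O)C3=C1OC(=O)C[C@@H]3c1ccccc1 | intermediate
19 | (3R)-3-[(2S,3R,6S)-4-hydroxy-2,3-dimethyl-6-(3-methylbut-2-en-1-yl)-6-[(2R)-5-methyl-2-(2-methylprop-1-en-1-yl)hex-5-en-1-yl]-5,7-dioxo-3,5,6,7-tetrahydro-2H-chromen-8-yl]-3-phenylpropanoic acid | C=C(C)CC[C@@H](C=C(C)C)C[C@@]1(CC=C(C)C)C(=O)C2=C(O)[C@H](C)[C@H](C)OC2=C([C@H](CC(=O)O)c2ccccc2)C1=O | target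

**Step count and least certain steps**

Total: 10 steps. Longest linear sequence: 10 steps (1 to 19); all other components are purchased.

Step 3 (key step). The likely failure is poor facial selectivity at the alkene, or loss of the cis relationship by enolisation after ring closure. The trans epimer is the more stable one, and C3–H is alpha to an aryl ketone in a medium that contains carbene and amidinium.
- Fallback, from 5 back to 6: the hydroacylation is run with the achiral salt 2-mesityl-6,7-dihydro-5H-pyrrolo[2,1-c][1,2,4]triazol-2-ium chloride and DBU without regard to C3. This should give 6 mixed with its trans epimer (2S,3S)-5,7-bis(methoxymethoxy)-2,3-dimethylchroman-4-one F1.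
- The mixture is converted with LiHMDS (THF, −78 °C) into lithium (2S)-5,7-bis(methoxymethoxy)-2,3-dimethyl-2H-chromen-4-olate F2 and quenched at −78 °C with 2,6-di-tert-butyl-4-methylphenol. Kinetic protonation anti to the pseudo-axial C2 methyl should place the C3 methyl cis, giving 6. Stereocontrol thus moves from C–C bond formation to C–H bond formation.

Step 5. The likely failure is incomplete regioselectivity (attack at C8 or double substitution) and methylene-bridged dimer formation, because C8 is also activated by O7 and O1.
- Fallback, from 6 back to 9: brief dilute HCl in MeOH at 0 °C cleaves only the chelated peri acetal and gives (2S,3R)-5-hydroxy-7-(methoxymethoxy)-2,3-dimethylchroman-4-one F3.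
- Magnesium-mediated ortho-formylation (MgCl2, Et3N, paraformaldehyde, MeCN, 60 °C) can only reach C6, the single position ortho to the free hydroxyl, and gives (2S,3R)-5-hydroxy-7-(methoxymethoxy)-2,3-dimethyl-4-oxochromane-6-carbaldehyde F4.
- NaBH4 (MeOH, −20 °C) reduces the aldehyde to (2S,3R)-5-hydroxy-6-(hydroxymethyl)-7-(methoxymethoxy)-2,3-dimethylchroman-4-one F5.
- p-TolSO2Na with HCl in MeOH exchanges the benzylic hydroxyl for the sulfone and removes the last acetal, arriving at 9 with the regiochemistry fixed by construction.

Step 6. The likely failure is capture of 11 by the C8 carbon of a second molecule instead of by the enamine, because the enamine is present only at catalyst level while the ring is a good carbon nucleophile.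
- Fallback, from 9 and 10 back to 12: 10 is condensed with (R)-1-amino-2-(methoxymethyl)pyrrolidine to the hydrazone (E)-N-[(2R)-2-(methoxymethyl)pyrrolidin-1-yl]-5-methylhex-5-en-1-imine F6.
- Its lithium azaenolate (LDA, THF, −78 °C, a little over 3 equiv) deprotonates 9, triggers sulfinate loss and adds to 11 as a stoichiometric nucleophile. This should give (2S,3R)-5,7-dihydroxy-6-[(2R)-2-{(E)-[(2R)-2-(methoxymethyl)pyrrolidin-1-yl]iminomethyl}-5-methylhex-5-en-1-yl]-2,3-dimethylchroman-4-one F7. The (R)-auxiliary is chosen to give this isomer.
- Hydrolysis with aqueous CuCl2 frees the aldehyde, which closes to 12.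

Step 8. The likely failure is O-acylation without the C–C bond-forming shift, or weak facial selectivity, because the nucleophile is a hindered, acyl-deactivated phenol.
- Fallback, from 14 back to 16: MgCl2, Et3N and paraformaldehyde formylate C8, the only free ring carbon, to give (2S,3R)-5,7-dihydroxy-2,3-dimethyl-6-[(2R)-5-methyl-2-(2-methylprop-1-en-1-yl)hex-5-en-1-yl]-4-oxochromane-8-carbaldehyde F8.
- A Z-selective Horner–Wadsworth–Emmons reaction with ethyl 2-(diphenoxyphosphoryl)acetate (NaH, THF), followed by spontaneous lactonisation, gives the coumarin (2S,3R)-5-hydroxy-2,3-dimethyl-6-[(2R)-5-methyl-2-(2-methylprop-1-en-1-yl)hex-5-en-1-yl]-2,3-dihydro-4H,8H-pyrano[2,3-f]chromene-4,8-dione F9.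
- Rhodium-catalysed asymmetric 1,4-addition of phenylboronic acid (Rh(acac)(C2H4)2, (R)-5,5'-bis(diphenylphosphino)-4,4'-bi-1,3-benzodioxole, dioxane/H2O, 60 °C) then installs the phenyl group and the R benzylic centre, giving 16.

Step 9. The likely failure is O- instead of C-allylation, with the reaction stalling at the aryl ether because dearomatisation is poorly rewarded while O7 is acylated. Facial control may also be weak, because the two CH2 substituents on C6 differ only at a distance.
- Fallback, from 16 directly to 19: LiOH in THF/H2O opens the lactone to the salt of (3R)-3-{(2S,3R)-5,7-dihydroxy-2,3-dimethyl-6-[(2R)-5-methyl-2-(2-methylprop-1-en-1-yl)hex-5-en-1-yl]-4-oxochroman-8-yl}-3-phenylpropanoic acid F10.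
- Prenyl bromide is added to the cold aqueous-methanolic solution. C-alkylation of the phloroglucinol dianion at C6, the carbon between two oxygens, now gives the stabilised triketone directly.
- After acidification, 19 is separated by chromatography from its C6 epimer (3R)-3-[(2S,3R,6R)-4-hydroxy-2,3-dimethyl-6-(3-methylbut-2-en-1-yl)-6-[(2R)-5-methyl-2-(2-methylprop-1-en-1-yl)hex-5-en-1-yl]-5,7-dioxo-3,5,6,7-tetrahydro-2H-chromen-8-yl]-3-phenylpropanoic acid F11. The two are diastereomers.

**Further compounds**

F1 | step 3 | (2S,3S)-5,7-bis(methoxymethoxy)-2,3-dimethylchroman-4-one | COCOc1cc(OCOC)c2C(=O)[C@@H](C)[C@H](C)Oc2c1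
F2 | step 3 | lithium (2S)-5,7-bis(methoxymethoxy)-2,3-dimethyl-2H-chromen-4-olate | [Li+].COCOc1cc(OCOC)c2C([O-])=C(C)[C@H](C)Oc2c1
F3 | step 5 | (2S,3R)-5-hydroxy-7-(methoxymethoxy)-2,3-dimethylchroman-4-one | COCOc1cc(O)c2C(=O)[C@H](C)[C@H](C)Oc2c1
F4 | step 5 | (2S,3R)-5-hydroxy-7-(methoxymethoxy)-2,3-dimethyl-4-oxochromane-6-carbaldehyde | COCOc1cc2c(C(=O)[C@H](C)[C@H](C)O2)c(O)c1C=O
F5 | step 5 | (2S,3R)-5-hydroxy-6-(hydroxymethyl)-7-(methoxymethoxy)-2,3-dimethylchroman-4-one | COCOc1cc2c(C(=O)[C@H](C)[C@H](C)O2)c(O)c1CO
F6 | step 6 | (E)-N-[(2R)-2-(methoxymethyl)pyrrolidin-1-yl]-5-methylhex-5-en-1-imine | C=C(C)CCC/C=N/N1CCC[C@@H]1COC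
F7 | step 6 | (2S,3R)-5,7-dihydroxy-6-[(2R)-2-{(E)-[(2R)-2-(methoxymethyl)pyrrolidin-1-yl]iminomethyl}-5-methylhex-5-en-1-yl]-2,3-dimethylchroman-4-one | C=C(C)CC[C@@H](/C=N/N1CCC[C@@H]1COC)Cc1c(O)cc2c(C(=O)[C@H](C)[C@H](C)O2)c1O
F8 | step 8 | (2S,3R)-5,7-dihydroxy-2,3-dimethyl-6-[(2R)-5-methyl-2-(2-methylprop-1-en-1-yl)hex-5-en-1-yl]-4-oxochromane-8-carbaldehyde | C=C(C)CC[C@@H](C=C(C)C)Cc1c(O)c(C=O)c2c(C(=O)[C@H](C)[C@H](C)O2)c1O
F9 | step 8 | (2S,3R)-5-hydroxy-2,3-dimethyl-6-[(2R)-5-methyl-2-(2-methylprop-1-en-1-yl)hex-5-en-1-yl]-2,3-dihydro-4H,8H-pyrano[2,3-f]chromene-4,8-dione | C=C(C)CC[C@@H](C=C(C)C)Cc1c(O)c2C(=O)[C@H](C)[C@H](C)Oc2c2C=CC(=O)Oc12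
F10 | step 9 | (3R)-3-{(2S,3R)-5,7-dihydroxy-2,3-dimethyl-6-[(2R)-5-methyl-2-(2-methylprop-1-en-1-yl)hex-5-en-1-yl]-4-oxochroman-8-yl}-3-phenylpropanoic acid | C=C(C)CC[C@@H](C=C(C)C)Cc1c(O)c2C(=O)[C@H](C)[C@H](C)Oc2c([C@H](CC(=O)O)c2ccccc2)c1O
F11 | step 9 | C6 epimer of 19, (3R)-3-[(2S,3R,6R)-4-hydroxy-2,3-dimethyl-6-(3-methylbut-2-en-1-yl)-6-[(2R)-5-methyl-2-(2-methylprop-1-en-1-yl)hex-5-en-1-yl]-5,7-dioxo-3,5,6,7-tetrahydro-2H-chromen-8-yl]-3-phenylpropanoic acid | C=C(C)CC[C@@H](C=C(C)C)C[C@]1(CC=C(C)C)C(=O)C2=C(O)[C@H](C)[C@H](C)OC2=C([C@H](CC(=O)O)c2ccccc2)C1=O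
A1 | alternative 1 | (2S,3R,10R)-5-hydroxy-2,3-dimethyl-6-[(4-methylphenyl)sulfonylmethyl]-10-phenyl-2,3,9,10-tetrahydro-4H,8H-pyrano[2,3-f]chromene-4,8-dione | Cc1ccc(cc1)S(=O)(=O)Cc1c(O)c2C(=O)[C@H](C)[C@H](C)Oc2c2[C@@H](c3ccccc3)CC(=O)Oc12
A2 | alternative 1 | tetracyclic lactol: (2S,3R)-2,3-dimethylchroman-4-one fused at C7–C8 to a (4R)-4-phenyl-dihydropyran-2-one (lactone on O7) and at C5–C6 to a (3R)-2-hydroxy-3-(3-methylbut-3-en-1-yl)tetrahydropyran (lactol on O5, anomers) | C=C(C)CC[C@@H]1Cc2c(OC1O)c1C(=O)[C@H](C)[C@H](C)Oc1c1[C@@H](c3ccccc3)CC(=O)Oc21
A3 | alternative 2 | 2-(trimethylsilyl)ethyl 2-[(2S,3R)-2,3-dimethyl-4-oxo-3,4-dihydro-2H-pyran-6-yl]acetate | C[Si](C)(C)CCOC(=O)CC1=CC(=O)[C@H](C)[C@H](C)O1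
A4 | alternative 2 | methyl (2R,4R)-2-(chlorocarbonyl)-7-methyl-2-(3-methylbut-2-en-1-yl)-4-(2-methylprop-1-en-1-yl)oct-7-enoate | C=C(C)CC[C@@H](C=C(C)C)C[C@@](CC=C(C)C)(C(=O)OC)C(Cl)=O
A5 | alternative 2 | 2-(trimethylsilyl)ethyl ester of the bicyclic trione: the ring A/ring B core of 19 with C6 configured as in 19 and a CO2CH2CH2Si(CH3)3 group on C8 in place of the benzylic arm | C=C(C)CC[C@@H](C=C(C)C)C[C@@]1(CC=C(C)C)C(=O)C2=C(O)[C@H](C)[C@H](C)OC2=C(C(=O)OCC[Si](C)(C)C)C1=O
A6 | alternative 3 | (4R)-5-hydroxy-7-(methoxymethoxy)-6-[(2E)-2-methylbut-2-enoyl]-4-phenyl-3,4-dihydro-2H-chromen-2-one | COCOc1cc2OC(=O)C[C@H](c3ccccc3)c2c(O)c1C(=O)/C(C)=C/C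
A7 | alternative 3 | (2S,3R,10R)-5-(methoxymethoxy)-2,3-dimethyl-10-phenyl-2,3,9,10-tetrahydro-4H,8H-pyrano[2,3-f]chromene-4,8-dione | COCOc1cc2OC(=O)C[C@H](c3ccccc3)c2c2O[C@@H](C)[C@@H](C)C(=O)c12
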